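**Strategy.** Ring A is not assembled as a cyclohexane. The plan rests on breaking C4–C5 together with C3–Br (decalin numbering; C19 = the future axial methyl on C4). In the target the equatorial C3–Br bond is antiperiplanar to the C4–C5 ring bond and C4 is quaternary, which is the imprint of a bromonium-triggered 1,2-shift. The precursor is a trans-fused bicycle in which ring B, already carrying the C9 arylmethyl group, is annulated to a 2-substituted cyclohept-2-en-1-ol, C10–C1–C2–C3=C4–C19(OH)–C5. NBS contracts this seven-membered ring to ring A in one operation, installing bromine at C3 and the quaternary C4, while C19 leaves the ring as the axial formyl group that is then reduced to the C4 methyl group.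

Key step: step 15

Remarks on the chemistry:
- Numbering and faces: ring A = C1, C2, C3, C4, C5, C10; ring B = C5–C10; β = the face of the C10 methyl group; Ar = 3-bromo-5-(methoxycarbonyl)-2-(pivaloyloxy)phenyl.
- Assumption 1: the (R)-oxazaborolidinium catalyst of step 7 is taken to give the (1S) adduct 14, by analogy with buta-1,3-diene and the same acrylate; if the sense proves opposite, the antipodal catalyst is used.
- Assumption 2: C19 is formed in step 9 as a mixture of carbinol epimers, both of which are carried on because C19 becomes the formyl carbon in step 15; the SMILES show the Felkin–Anh epimer.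

Step 1
Reactants: 1 methyl 4-hydroxy-3-methylbenzoate
Product: 2 methyl 3-bromo-4-hydroxy-5-methylbenzoate
Conditions: Br2, AcOH, rt
Reagents that add atoms: bromine BrBr
Why: Electrophilic aromatic bromination; the phenol directs to its only free ortho position, the para position being occupied by the ester.

Step 2
Reactants: 2 methyl 3-bromo-4-hydroxy-5-methylbenzoate
Product: 3 methyl 3-bromo-5-methyl-4-(pivaloyloxy)benzoate
Conditions: PivCl, Et3N, DMAP (cat.), CH2Cl2, 0 °C to rt
Reagents that add atoms: pivaloyl chloride CC(C)(C)C(Cl)=O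
Why: DMAP-catalysed O-acylation of the hindered phenol gives a pivalate that is meant to last until it is cleaved together with the methyl ester in step 20.

Step 3
Reactants: 3 methyl 3-bromo-5-methyl-4-(pivaloyloxy)benzoate
Product: 4 methyl 3-bromo-5-(bromomethyl)-4-(pivaloyloxy)benzoate
Conditions: NBS, AIBN (cat.), PhCF3, 85 °C
Reagents that add atoms: N-bromosuccinimide O=C1CCC(=O)N1Br
Why: Wohl–Ziegler bromination of the only benzylic methyl group; the deactivated ring and both esters are inert to the radical chain.

Step 4
Reactants: 5 N-tert-butylethanimine; 6 2,3-dibromoprop-1-ene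
Product: 9 4-bromopent-4-enal, via lithium aza-enolate 7 (not isolated), via alkylated imine 8 (not isolated)
Conditions: LDA, THF, −78 °C; then 6, −78 to 0 °C; then aq. oxalic acid, rt
Reagents that add atoms: water O
Why: Aza-enolate (metalloenamine) alkylation by SN2 displacement of the allylic bromide of 6, followed by mild acid hydrolysis of the imine, which leaves the vinyl bromide intact.

Step 5
Reactants: 9 4-bromopent-4-enal
Product: 10 2-(3-bromobut-3-en-1-yl)-1,3-dioxolane
Conditions: ethylene glycol, TsOH·H2O (cat.), benzene, reflux (Dean–Stark)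
Reagents that add atoms: ethylene glycol OCCO
Why: Acid-catalysed acetalisation masks the aldehyde as a dioxolane that should tolerate the later organolithium, bromonium and hydride reagents.

Step 6
Reactants: 11 (E)-pent-3-en-2-one
Product: 12 (E)-2-(triisopropylsilyloxy)penta-1,3-diene
Conditions: TIPSOTf, Et3N, Et2O, 0 °C to rt
Reagents that add atoms: triisopropylsilyl triflate CC(C)[Si](OS(=O)(=O)C(F)(F)F)(C(C)C)C(C)C
Why: Soft enolisation and O-silylation on the methyl side of the enone gives the cross-conjugated 2-silyloxy diene with the (E)-propenyl unit unchanged.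

Step 7
Reactants: 12 (E)-2-(triisopropylsilyloxy)penta-1,3-diene; 13 2,2,2-trifluoroethyl acrylate
Product: 14 2,2,2-trifluoroethyl (1S,2R)-2-methyl-4-(triisopropylsilyloxy)cyclohex-3-ene-1-carboxylate
Conditions: (R)-o-tolyl oxazaborolidine from (R)-α,α-diphenylprolinol, activated with HNTf2 (20 mol%), CH2Cl2, −78 to −40 °C
Reagents that add atoms: none
Why: Catalytic enantioselective Diels–Alder reaction in which the silyloxy group ("para") and the terminal methyl ("ortho") both direct C10 to the acrylate α-carbon, the chiral Lewis acid shields one face of the bound acrylate and so sets C5 (the one centre relayed to all others), and the endo transition state gives the cis methyl/ester pair.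

Step 8
Reactants: 14 Diels–Alder ester
Product: 15 (1S,2R)-2-methyl-4-(triisopropylsilyloxy)cyclohex-3-ene-1-carbaldehyde
Conditions: DIBAL-H (i-Bu2AlH, 1.05 equiv), CH2Cl2, −78 °C; Rochelle salt work-up; used crude at once
Reagents that add atoms: none
Why: Partial reduction of the activated trifluoroethyl ester stops at the aluminium hemiacetal, which gives the aldehyde on work-up; immediate use avoids epimerisation at C5.

Step 9
Reactants: 10 2-(3-bromobut-3-en-1-yl)-1,3-dioxolane; 15 aldehyde
Product: 18 triethylsilyl ether of the C19 allylic alcohol, via vinyllithium reagent 16 (not isolated), via lithium alkoxide 17 (not isolated)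
Conditions: 10, t-BuLi (2 equiv), Et2O, −78 °C; then 15, −78 °C; then TESCl, HMPA, −78 °C to rt
Reagents that add atoms: chlorotriethylsilane CC[Si](Cl)(CC)CC
Why: Bromine–lithium exchange, 1,2-addition of the 2-lithioalkene to the aldehyde (Felkin–Anh sense; the C19 configuration is inconsequential) and O-silylation of the alkoxide in the same flask.

Step 10
Reactants: 18 bis-silyl ether
Product: 19 (4S)-3-methyl-4-[1-(triethylsilyloxy)-2-methylene-4-(1,3-dioxolan-2-yl)butyl]cyclohex-2-en-1-one
Conditions: Pd(OAc)2 (10 mol%), O2 (1 atm), DMSO, 60 °C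
Reagents that add atoms: none
Why: Saegusa–Ito oxidation (aerobic variant): the palladium enolate at C9 can only eliminate the C10 hydrogen, which gives the C9=C10 enone, erases the C10 centre and leaves C5 untouched.

Step 11
Reactants: 19 enone
Product: 20 trimethylsilyl enol ether (C8–OSiMe3, C8=C9) with quaternary C10 (methyl cis and but-3-enyl trans to the C5 side chain)
Conditions: but-3-enylmagnesium bromide (2 equiv), CuBr·SMe2 (20 mol%), TMSCl, HMPA, THF, −78 to −40 °C; Et3N quench
Reagents that add atoms: but-3-enylmagnesium bromide C=CCC[Mg]Br; chlorotrimethylsilane C[Si](C)(C)Cl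
Why: Copper-catalysed, TMSCl-accelerated conjugate addition in which the nucleophile attacks C10 anti to the pseudoaxial C5 side chain, setting the quaternary C10 centre, while the enolate is trapped regiospecifically as the C8–C9 silyl enol ether.

Step 12
Reactants: 20 silyl enol ether; 4 methyl 3-bromo-5-(bromomethyl)-4-(pivaloyloxy)benzoate
Product: 23 C9-arylmethyl ketone (ArCH2 cis to the C10 methyl), via lithium enolate 21 (not isolated), via C9-epimeric ketone 22 (not isolated)
Conditions: MeLi (1.0 equiv), THF, 0 °C; then 4, DMPU, −78 to 0 °C; then DBU, toluene, 60 °C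
Reagents that add atoms: none
Why: Regiospecific lithium enolate generation by Si–O cleavage and SN2 alkylation at C9, where axial attack anti to the C10 methyl gives epimer 22, which DBU equilibrates through the enolate to the more stable equatorial isomer 23 (C9 set under thermodynamic control and re-equilibrated in step 17).

Step 13
Reactants: 23 ketone
Product: 25 bis-dioxolane allylic alcohol, via hydroxy ketone 24 (not isolated)
Conditions: ethylene glycol, PPTS (cat.), benzene, reflux (Dean–Stark)
Reagents that add atoms: ethylene glycol OCCO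
Why: Acid-catalysed ketalisation protects the C8 ketone against the hydrazone chemistry of step 16, and the same acidic diol medium solvolyses the triethylsilyl ether to free the C19 hydroxyl.

Step 14
Reactants: 25 diene
Product: 26 trans-fused bicyclic cyclohept-2-en-1-ol (C3=C4, C19–OH)
Conditions: second-generation Grubbs catalyst (H2IMes)(PCy3)Cl2Ru=CHPh (5 mol%), 1,4-benzoquinone (10 mol%), CH2Cl2 (5 mM), 40 °C
Reagents that add atoms: none
Why: Ring-closing olefin metathesis between the monosubstituted and the 1,1-disubstituted alkene closes the seven-membered ring at C3=C4 with loss of ethylene, the trans relation of the two tethers having been fixed in step 11.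

Step 15
Reactants: 26 bicyclic allylic alcohol
Product: 27 3β-bromo-4β-formyl trans-decalin (ring A complete)
Conditions: NBS (1.1 equiv), NaHCO3, CH2Cl2, −20 to 0 °C, dark
Reagents that add atoms: N-bromosuccinimide O=C1CCC(=O)N1Br
Why: NBS delivers Br+ to the outer face of the C3=C4 alkene, and as the bromonium ion opens toward the tertiary C4 the C19–C5 bond, held nearly parallel to the C4 p-orbital on the inner face, shifts from C19 to C4 while the hydroxyl lone pair turns C19 into a protonated aldehyde that loses H+ to succinimide (halonium-induced semipinacol rearrangement). The closest known reactions are the NBS-triggered 1,2-carbon shifts of 2-substituted allylic alcohols and the Lewis-acid ring contraction of 2,3-epoxycycloalkanols to cycloalkanecarbaldehydes with an α-quaternary carbon. Ring A is closed by a suprafacial 1,2-alkyl shift of C5 (ring contraction from seven to six atoms, retention at C5), not by a cyclisation. C3 and C4 are created together by anti addition of Br and C5 across the cis ring alkene, which places Br and the C4 chain equatorial and the formyl group axial; their relation to C5 and C10 is controlled by the trans ring fusion, which holds the cycloheptene in the chair whose inner face carries C5 and which collapses directly to the chair trans-decalin. The step needs face selectivity and migration of C5 in preference to hydride shift, oxygen attack or proton loss: only the C19–C5 bond is antiperiplanar to an outer-face bromonium ion, no other alkene is present, the arene is deactivated and the chain aldehyde is masked.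

Step 16
Reactants: 27 bromo aldehyde
Product: 29 C4-methyl compound, via tosylhydrazone 28 (not isolated)
Conditions: TsNHNH2, THF/EtOH, 50 °C; then catecholborane, CHCl3, 0 °C; then NaOAc·3H2O, 60 °C
Reagents that add atoms: none
Why: Caglioti-type deoxygenation in which the tosylhydrazone is reduced at C=N by the borane and the hydrazine then loses sulfinate and dinitrogen under acetate buffering, turning the axial formyl group into the C4 methyl group without strong base.

Step 17
Reactants: 29 bis-dioxolane
Product: 30 keto aldehyde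
Conditions: 2 M aq. HCl, THF, rt to 40 °C
Reagents that add atoms: water O
Why: Aqueous acid hydrolysis of both dioxolanes; the regenerated C8 ketone equilibrates C9 to the equatorial arylmethyl configuration of the trans-decalin.

Step 18
Reactants: 30 keto aldehyde
Product: 31 keto alkene carrying the 4-methylpent-3-enyl chain
Conditions: isopropyltriphenylphosphonium iodide, n-BuLi, THF, 0 °C; then 30, −78 to 0 °C
Reagents that add atoms: isopropyltriphenylphosphonium iodide CC(C)[P+](c1ccccc1)(c1ccccc1)c1ccccc1.[I-]
Why: Wittig olefination with the non-stabilised isopropylidene ylide at low temperature should select the unhindered aldehyde over the hindered C8 ketone and the esters and gives the trisubstituted alkene directly.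

Step 19
Reactants: 31 ketone
Product: 32 methyl ester pivalate of the target
Conditions: Zn, CH2Br2, TiCl4 (reagent pre-formed at 5 °C), THF/CH2Cl2, 0 °C to rt
Reagents that add atoms: dibromomethane BrCBr
Why: Takai–Lombardo methylenation, in which the non-basic zinc–titanium methylene reagent converts the hindered, epimerisable ketone into the exocyclic alkene without enolisation and spares esters, the alkyl bromide and the aryl bromide.

Step 20
Reactants: 32 protected target
Product: 33 callophycoic acid H
Conditions: LiOH·H2O, THF/MeOH/H2O, 50 °C; then 1 M HCl to pH 3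
Reagents that add atoms: water O
Why: Saponification cleaves the methyl ester and the aryl pivalate in one operation; the equatorial neopentyl bromide has neither an open backside nor an antiperiplanar hydrogen and should survive hydroxide.

**Compound list**

1 | methyl 4-hydroxy-3-methylbenzoate | COC(=O)c1ccc(O)c(C)c1 | starting material
2 | methyl 3-bromo-4-hydroxy-5-methylbenzoate | COC(=O)c1cc(C)c(O)c(Br)c1 | intermediate
3 | methyl 3-bromo-5-methyl-4-(pivaloyloxy)benzoate | COC(=O)c1cc(C)c(OC(=O)C(C)(C)C)c(Br)c1 | intermediate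
4 | methyl 3-bromo-5-(bromomethyl)-4-(pivaloyloxy)benzoate (ArCH2Br) | COC(=O)c1cc(CBr)c(OC(=O)C(C)(C)C)c(Br)c1 | intermediate
5 | N-tert-butylethanimine | CC=NC(C)(C)C | starting material
6 | 2,3-dibromoprop-1-ene | C=C(Br)CBr | starting material
7 | lithium N-tert-butyl-N-vinylamide (aza-enolate of 5) | [Li]N(C=C)C(C)(C)C | intermediate
8 | N-tert-butyl-4-bromopent-4-en-1-imine | C=C(Br)CCC=NC(C)(C)C | intermediate
9 | 4-bromopent-4-enal | C=C(Br)CCC=O | intermediate
10 | 2-(3-bromobut-3-en-1-yl)-1,3-dioxolane | C=C(Br)CCC1OCCO1 | intermediate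
11 | (E)-pent-3-en-2-one | C/C=C/C(C)=O | starting material
12 | (E)-2-(triisopropylsilyloxy)penta-1,3-diene | C=C(O[Si](C(C)C)(C(C)C)C(C)C)/C=C/C | intermediate
13 | 2,2,2-trifluoroethyl acrylate | C=CC(=O)OCC(F)(F)F | starting material
14 | 2,2,2-trifluoroethyl (1S,2R)-2-methyl-4-(triisopropylsilyloxy)cyclohex-3-ene-1-carboxylate (cis) | CC(C)[Si](OC1=C[C@@H](C)[C@@H](C(=O)OCC(F)(F)F)CC1)(C(C)C)C(C)C | intermediate
15 | (1S,2R)-2-methyl-4-(triisopropylsilyloxy)cyclohex-3-ene-1-carbaldehyde | CC(C)[Si](OC1=C[C@@H](C)[C@@H](C=O)CC1)(C(C)C)C(C)C | intermediate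
16 | [4-(1,3-dioxolan-2-yl)but-1-en-2-yl]lithium | [Li]C(=C)CCC1OCCO1 | intermediate
17 | lithium alkoxide of 1-[(1S,2S)-2-methyl-4-(triisopropylsilyloxy)cyclohex-3-enyl]-2-methylene-4-(1,3-dioxolan-2-yl)butan-1-ol (C19 as drawn) | CC(C)[Si](OC1=C[C@@H](C)[C@@H]([C@@H](O[Li])C(=C)CCC2OCCO2)CC1)(C(C)C)C(C)C | intermediate
18 | triethylsilyl ether of the same C19 alcohol (ring still the triisopropylsilyl enol ether) | CC(C)[Si](OC1=C[C@@H](C)[C@@H]([C@@H](O[Si](CC)(CC)CC)C(=C)CCC2OCCO2)CC1)(C(C)C)C(C)C | intermediate
19 | (4S)-3-methyl-4-[1-(triethylsilyloxy)-2-methylene-4-(1,3-dioxolan-2-yl)butyl]cyclohex-2-en-1-one | O=C1C=C(C)[C@@H]([C@@H](O[Si](CC)(CC)CC)C(=C)CCC2OCCO2)CC1 | intermediate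
20 | C8–C9 trimethylsilyl enol ether; C10 bears methyl (cis to the C5 side chain) and but-3-enyl (trans) | C[Si](C)(C)OC1=C[C@](C)(CCC=C)[C@@H]([C@@H](O[Si](CC)(CC)CC)C(=C)CCC2OCCO2)CC1 | intermediate
21 | lithium enolate corresponding to 20 | [Li]OC1=C[C@](C)(CCC=C)[C@@H]([C@@H](O[Si](CC)(CC)CC)C(=C)CCC2OCCO2)CC1 | intermediate
22 | C9-epimeric ketone (ArCH2 trans to the C10 methyl, axial) | O=C1CC[C@H]([C@@H](O[Si](CC)(CC)CC)C(=C)CCC2OCCO2)[C@@](C)(CCC=C)[C@H]1Cc1cc(C(=O)OC)cc(Br)c1OC(=O)C(C)(C)C | intermediate
23 | cyclohexanone (C8=O) with C9 ArCH2 (cis to C10 methyl, equatorial), C10 methyl and but-3-enyl, C5 1-(triethylsilyloxy)-2-methylene-4-(1,3-dioxolan-2-yl)butyl (cis to C10 methyl) | O=C1CC[C@H]([C@@H](O[Si](CC)(CC)CC)C(=C)CCC2OCCO2)[C@@](C)(CCC=C)[C@@H]1Cc1cc(C(=O)OC)cc(Br)c1OC(=O)C(C)(C)C | intermediate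
24 | hydroxy ketone (23 without the triethylsilyl group) | O=C1CC[C@H]([C@@H](O)C(=C)CCC2OCCO2)[C@@](C)(CCC=C)[C@@H]1Cc1cc(C(=O)OC)cc(Br)c1OC(=O)C(C)(C)C | intermediate
25 | C8 ethylene ketal of 24 (bis-dioxolane allylic alcohol) | C12(OCCO1)CC[C@H]([C@@H](O)C(=C)CCC3OCCO3)[C@@](C)(CCC=C)[C@@H]2Cc1cc(C(=O)OC)cc(Br)c1OC(=O)C(C)(C)C | intermediate
26 | trans-fused bicycle: ring B (C8 ketal, C9β ArCH2, C10β methyl, 5α-H) annulated to the ring C10–C1–C2–C3=C4–C19(OH)–C5; C4 bears 2-(1,3-dioxolan-2-yl)ethyl; C19–OH pseudo-equatorial | C12(OCCO1)CC[C@@H]3[C@@H](O)C(CCC4OCCO4)=CCC[C@@]3(C)[C@@H]2Cc1cc(C(=O)OC)cc(Br)c1OC(=O)C(C)(C)C | intermediate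
27 | trans-decalin: 3β-Br (equatorial), C4 with axial β-CHO and equatorial α-2-(1,3-dioxolan-2-yl)ethyl, 5α-H, 10β-methyl, 9β-CH2Ar, C8 ketal | C12(OCCO1)CC[C@@H]3[C@@](C=O)(CCC4OCCO4)[C@H](Br)CC[C@@]3(C)[C@@H]2Cc1cc(C(=O)OC)cc(Br)c1OC(=O)C(C)(C)C | intermediate
28 | N-tosylhydrazone of 27 | C12(OCCO1)CC[C@@H]3[C@@](C=NNS(=O)(=O)c5ccc(C)cc5)(CCC4OCCO4)[C@H](Br)CC[C@@]3(C)[C@@H]2Cc1cc(C(=O)OC)cc(Br)c1OC(=O)C(C)(C)C | intermediate
29 | as 27 with the axial CHO replaced by CH3 (4β-methyl) | C12(OCCO1)CC[C@@H]3[C@@](C)(CCC4OCCO4)[C@H](Br)CC[C@@]3(C)[C@@H]2Cc1cc(C(=O)OC)cc(Br)c1OC(=O)C(C)(C)C | intermediate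
30 | 8-ketone with 3-oxopropyl chain on C4 (keto aldehyde) | O=C1CC[C@@H]2[C@@](C)(CCC=O)[C@H](Br)CC[C@@]2(C)[C@@H]1Cc1cc(C(=O)OC)cc(Br)c1OC(=O)C(C)(C)C | intermediate
31 | 8-ketone with 4-methylpent-3-enyl chain on C4 | O=C1CC[C@@H]2[C@@](C)(CCC=C(C)C)[C@H](Br)CC[C@@]2(C)[C@@H]1Cc1cc(C(=O)OC)cc(Br)c1OC(=O)C(C)(C)C | intermediate
32 | callophycoic acid H methyl ester O-pivalate | C=C1CC[C@@H]2[C@@](C)(CCC=C(C)C)[C@H](Br)CC[C@@]2(C)[C@@H]1Cc1cc(C(=O)OC)cc(Br)c1OC(=O)C(C)(C)C | intermediate
33 | callophycoic acid H | C=C1CC[C@@H]2[C@@](C)(CCC=C(C)C)[C@H](Br)CC[C@@]2(C)[C@@H]1Cc1cc(C(=O)O)cc(Br)c1O | target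

**Step count.** Total: 20 steps. Longest linear sequence: 15 steps (steps 6–20, from (E)-pent-3-en-2-one 11).

**Steps most likely to fail**

Step 15 (key step). Bromine may be delivered to the inner face of a boat-like conformer, which would give the wrong C3/C4 pair. The bromonium ion may also be captured by the free hydroxyl or an acetal oxygen, or lose a proton to give an allylic bromide, before C5 migrates. The fallback sets out from 23 and returns at 27; it keeps the hydroxyl silylated so that oxygen can act only as a cation-stabilising donor. Ketone 23 is ketalised under aprotic conditions (1,2-bis(trimethylsilyloxy)ethane, TMSOTf cat., CH2Cl2, −78 °C) to the silyl ether ketal F1. Ring-closing metathesis as in step 14 gives the silyl ether of the cycloheptenol F2. F2 is rearranged with 2,4,4,6-tetrabromocyclohexa-2,5-dienone in CH2Cl2/MeNO2 at −40 °C (silyl-ether variant of the semipinacol shift, silicon lost on work-up) to 27.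

Step 16. Condensation at the neopentyl, axial aldehyde may be slow or incomplete, and hydride transfer to the hindered C=N bond may stall. The fallback sets out from 27 and returns at 29 by a Wolff–Kishner reduction through an N-silyl hydrazone. Aldehyde 27 with 1,2-bis(tert-butyldimethylsilyl)hydrazine and Sc(OTf)3 (cat.) gives the N-silyl hydrazone F3, which KOt-Bu in DMSO/t-BuOH at room temperature converts into 29. 1,3-Elimination to a cyclopropane is disfavoured because the equatorial C3–Br bond is not antiperiplanar to the C4–C19 bond. Any loss of the pivalate would be harmless, since it is removed in step 20.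

Step 12. Alkylation next to the quaternary C10 may be slow enough to allow proton transfer between enolate and product (loss of regiocontrol, dialkylation) or attack of the enolate on the ester groups, and epimerisation at C9 may be incomplete. The fallback sets out from 20 and 4 and returns at 23 by aldol condensation and conjugate reduction. Bromide 4 is oxidised with N-methylmorpholine N-oxide (Kornblum-type oxidation) to the aryl aldehyde F4. Mukaiyama aldol addition of 20 to F4 (BF3·OEt2, CH2Cl2, −78 °C) gives the β-hydroxy ketone F5 regiospecifically at C9. MsCl/Et3N and then DBU give the benzylidene ketone F6. Conjugate reduction with [(Ph3P)CuH]6 followed by DBU equilibration gives 23.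

**Further compounds**

F1 | step 15 | C8 ethylene ketal of 23 with the C19 triethylsilyl ether retained | C12(OCCO1)CC[C@H]([C@@H](O[Si](CC)(CC)CC)C(=C)CCC3OCCO3)[C@@](C)(CCC=C)[C@@H]2Cc1cc(C(=O)OC)cc(Br)c1OC(=O)C(C)(C)C
F2 | step 15 | C19 triethylsilyl ether of cycloheptenol 26 | C12(OCCO1)CC[C@@H]3[C@@H](O[Si](CC)(CC)CC)C(CCC4OCCO4)=CCC[C@@]3(C)[C@@H]2Cc1cc(C(=O)OC)cc(Br)c1OC(=O)C(C)(C)C
F3 | step 16 | N-(tert-butyldimethylsilyl)hydrazone of aldehyde 27 | C12(OCCO1)CC[C@@H]3[C@@](C=NN[Si](C)(C)C(C)(C)C)(CCC4OCCO4)[C@H](Br)CC[C@@]3(C)[C@@H]2Cc1cc(C(=O)OC)cc(Br)c1OC(=O)C(C)(C)C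
F4 | step 12 | methyl 3-bromo-5-formyl-4-(pivaloyloxy)benzoate | COC(=O)c1cc(C=O)c(OC(=O)C(C)(C)C)c(Br)c1
F5 | step 12 | C9 aldol adduct of 20 and F4 (β-hydroxy ketone, mixture at C9 and the carbinol carbon) | O=C1CC[C@H]([C@@H](O[Si](CC)(CC)CC)C(=C)CCC2OCCO2)[C@@](C)(CCC=C)C1C(O)c1cc(C(=O)OC)cc(Br)c1OC(=O)C(C)(C)C
F6 | step 12 | C9 arylmethylidene ketone (either alkene isomer) | O=C1CC[C@H]([C@@H](O[Si](CC)(CC)CC)C(=C)CCC2OCCO2)[C@@](C)(CCC=C)C1=Cc1cc(C(=O)OC)cc(Br)c1OC(=O)C(C)(C)C
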